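(All runs were computed on assumed constants, and the scatter is random.)

**The decision.** I choose to reckon these flasks by the gas and not by X.

| flask | X | G | temperature | remark | time |
|---|---|---|---|---|---|
| delta | 0.022 M (fed, over 2.5 min) | 12 mM (held) | 0 °C | run made earlier; the fed solution adds 0.10 times the starting volume |  |
| east | 0.040 M (fed, over 2.5 min) | 12 mM (held) |  | at 0 °C throughout; the fed solution adds 0.10 times the starting volume | 50 min |
| north | 0.020 M (fed, over 2.5 min) | 12 mM (held) |  | at 0 °C until 2.5 min, from then on at 40 °C; the fed solution adds 0.10 times the starting volume | 50 min |

- delta (time / min: E / %): 2.50: 42.8; 5.00: 83.7; 8.00: 94.3; 10.0: 93.5; 12.0: 93.0; 15.0: 93.0; 20.0: 93.7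

(scatter of a reading: 0.5 percentage points)

- charges are per starting volume, the dose included; the dosed solution carries all of it
- the earlier runs were read with a standard deviation of 0.5 percentage points
- at the start none of G is in solution
- the earlier runs do not show what temperature does; that part of a forecast is a guess

* which one finishes higher in amount of E, in percent of the X charged ("neither" within 2 percentage points) (east / north / neither)
* amount of E at the end, in percent of the X charged, east
* amount of E at the end, in percent of the X charged, north

**Gas supply.** In delta, E grows by 3.77 mM min⁻¹ up to the first reading and by 3.60 mM min⁻¹ up to the second, although [X] is changing. I call this second figure the gas supply: the E made per minute, per starting volume. X arrives at 8.80 mM min⁻¹, faster than the supply, so I take the transfer of G as the rate-limiting step, with X waiting for gas.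

**Rule of thumb.** Charge over supply gives the hold-up time: 6.11 min in delta, 11.1 min in east and 5.56 min in north. The readings of delta level off near 93.0%, so I read 7.00% of its X as gone elsewhere. At one temperature I let this loss grow in step with the hold-up, which puts east at 87.3%.

**The border.** That rule stops in north, where the warming comes at 2.5 min, with 45.0% of the hold-up passed. By this reckoning, the rest of the X in north waits in the warm. The earlier runs show nothing of temperature, so this part is my guess: the loss doubles every 10 degrees, a factor of 16.0, and the supply stays. I then let gas and loss share that rest as one to 1.12, which puts north at 70.9%, lower than my figure for east.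

**The forecast.** The forecast differs: it names north, with east at 81% and north at 88%, saying of north that “The side reaction may speed up and E may slowly degrade”.

**The result.** The flasks give east: east 82.6% and north 66.6%, which are 4.7 percentage points and 4.3 points below my figures.

    X + Z ⇌ E + D (K = 270, k = 6.91 M⁻¹ s⁻¹, Ea = 37.0 kJ mol⁻¹, ΔH = −17.0 kJ mol⁻¹)
    G ⇌ Z, rate k2*(csat - [Z]) (kL = 0.00619 s⁻¹)
    X + D → L (k = 0.0676 M⁻¹ s⁻¹, Ea = 50.0 kJ mol⁻¹)
    (constants at 0 °C)

**The comparison.** At 3.12 min in north, the E step, counted forward alone, uses X 2.8 times as fast as the L step. The half-life of X by the L step alone is then 1.1 min, shorter than the 3.06 min of hold-up that my reckoning leaves in north after the warming.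

**A neighbour.** Take north with 0.034 M of X. The hold-up becomes 9.45 min, 26.5% of it passes in the cold, and the same split of the rest gives 61.2%. The computed neighbour flask gives 57.7%.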